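The coupling partner and the substrate are taken to go one for one, so the substrate that can react in a flask is bounded by the partner charged. In spring, noon, summer and dusk the partner, at 0.120 M against 0.20 M of substrate, is the limiting reagent, and its balance sets a ceiling of 60.0% of the substrate charge.

common to all: substrate 0.20 M
- Thursday's: coupling partner 0.080 M; free catalyst 0.50 mM; run made earlier
- Friday's: coupling partner 0.060 M; free catalyst 0.50 mM; run made earlier
- spring: coupling partner 0.120 M; free catalyst 0.50 mM; time 50 min
- noon: coupling partner 0.120 M; free catalyst 1.0 mM; time 50 min
- summer: coupling partner 0.120 M; free catalyst 2.0 mM; time 50 min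
- dusk: coupling partner 0.120 M; free catalyst 4.0 mM; time 50 min

| run | time / min | target / % |
|---|---|---|
| Thursday's | 8.00 | 4.2 |
| Thursday's | 15.0 | 6.9 |
| Thursday's | 25.0 | 9.7 |
| Thursday's | 30.0 | 9.3 |
| Friday's | 4.00 | 1.4 |
| Friday's | 10.0 | 5.1 |
| Friday's | 20.0 | 7.5 |
| Friday's | 30.0 | 8.6 |

(each reading ± 0.5 percentage points)

* amount of target at the end, in percent of the substrate charged for spring, noon, summer, dusk, in this order
* how that number moves from the first to the last of them (rises all the way / falls all the way / hardly changes / falls, then rises / rises, then falls)

Thursday's first reading gives a rate of 0.00525 min⁻¹ as a fraction of the substrate charge. Dividing the ceiling by this rate, taken over unchanged from Thursday's flask, gives the exhaustion time, the time a flask needs to use up its limiting reagent at a steady rate: 114 min for spring. No earlier run varies the catalyst, so this reckoning guesses that the rate follows the catalyst charge. That shortens the exhaustion time to 57.1 min for noon, 28.6 min for summer and 14.3 min for dusk.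

By 25.0 min, Thursday's target reads 9.7% and has levelled within the scatter, yet that rate over that time comes to a third of Thursday's ceiling. This reckoning therefore assumes that target is lost as it forms; a dying catalyst is the other reading it leaves open. Rate over plateau gives a first-order loss of 0.0541 min⁻¹. In this reckoning target builds until the exhaustion time and afterwards simply decays. The reckoned end values are 9.05% for spring, 18.1% for noon, 9.57% for summer and 6.05% for dusk.

The weak link is the loss constant, which rests on Thursday's first reading and its plateau reading, each with a scatter of 0.5 percentage points. Friday's readings give a rate of 0.00510 min⁻¹ and a loss of 0.0593 min⁻¹. With these, noon comes to 16.3% and summer, exhausted at 29.4 min, to 8.37%. Reckoned noon stays above reckoned summer, so this reckoning expects a row that rises, then falls.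

The forecast differs: 17%, 28%, 40% and 50%, so rises all the way, on the ground that “Both causes predict that more catalyst wins the competition.”

The flasks give 11.2%, 14.3%, 6.17% and 4.22%: rises, then falls.

    coupling partner + free catalyst → catalyst intermediate A (k = 390 M⁻¹ min⁻¹)
    catalyst intermediate A ⇌ catalyst intermediate B (K = 0.140, k = 22.0 min⁻¹)
    catalyst intermediate B ⇌ by-product + catalyst intermediate C (K = 0.510 M, k = 33.0 min⁻¹)
    substrate + catalyst intermediate C → catalyst intermediate D (k = 19000 M⁻¹ min⁻¹)
    catalyst intermediate D → free catalyst + target (k = 49.0 min⁻¹)
    target → over-reaction product (k = 0.0600 min⁻¹)

In spring, the half-life of target by its reaction to over-reaction product alone, 12 min, is shorter than the 50 min of the run. The exhaustion time of 114 min, divided by the catalyst ratio of 4.00, gives 28.6 min for summer, but at 25.0 min, earlier than that, summer holds 0.702% of its partner. Divided by 2.00, it gives 57.1 min for noon, but at 50.0 min, again earlier, noon holds 0.711% of its partner.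

The readings were generated by integration with made-up constants; scatter was added.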